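The cyclohexene ring hides a meso 7-oxanorbornene. O5 can be tied back to C2 as an oxygen bridge, and the cis pair O1/O6 is the enediol of vinylene carbonate. The precursors of the key step are thus two flat, achiral, commercial heterocycles. Their Diels–Alder reaction, furan (C2–C5, O5) plus vinylene carbonate (C1, C6), forms C1–C2 and C5–C6 together. In the endo mode it sets O1 and O6 cis to each other and trans to O5. Catalytic monobenzoylation then breaks the symmetry. Exo addition of a hydroxymethyl anion equivalent to the C6 ketone builds the tertiary carbinol. A rhodium-catalysed anti SN2′ opening with benzoic acid releases C2=C3, the C4 benzoate and the C5 hydroxyl.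

Key step: step 1

Numbering used in the text (target numbering): C1 and C4 carry the benzoates, C2=C3 is the alkene, C5 carries the secondary hydroxyl, and C6 carries the tertiary hydroxyl and CH2OH. On is the oxygen on Cn.

Assumption: the senses of induction of the chiral ligands in steps 3 and 7 are taken by analogy with cis-cycloalkane-1,2-diols and with meso oxabicyclic alkenes. If either is opposite on these substrates, the antipodal ligand is used and nothing else changes.

Step 1
Reactants: 1 furan; 2 vinylene carbonate (1,3-dioxol-2-one)
Product: 3 endo-(3aR,4S,7R,7aS)-3a,4,7,7a-tetrahydro-4,7-epoxy-1,3-benzodioxol-2-one (meso; carbonate on the face opposite to the oxygen bridge)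
Conditions: excess furan as solvent, sealed tube, 125 °C, 20 h; endo isomer separated from the exo isomer by crystallisation
Reagents that add atoms: none
Why: This is a concerted, suprafacial thermal [4+2] cycloaddition (Diels–Alder reaction) in which furan C2 and C5 bond to the two alkene carbons of 2, so the future C1–C2 and C5–C6 bonds arise together and the six-membered carbocycle closes in one intermolecular event as part of a 7-oxanorbornene. The closest known reaction type is the thermal cycloaddition of furans with cyclic cis-dienophiles. The cis geometry of the cyclic dienophile fixes O1 and O6 cis, and the endo transition state places both on the face opposite to the oxygen bridge (the future O5), which is the O6/O5 trans relation of the target. All four new stereocentres are thereby set relative to each other, and because the product is meso no absolute control is needed at this stage. Regiochemistry is no issue because both partners are symmetric. The selectivity needed is endo over exo; it is expected to be weak because the cycloaddition is reversible, so 3 is separated and the exo isomer is reheated with furan to re-equilibrate.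

Step 2
Reactants: 3 endo carbonate adduct
Product: 4 (1R,2R,3S,4S)-7-oxabicyclo[2.2.1]hept-5-ene-2,3-diol (meso endo,endo-diol)
Conditions: K2CO3 (cat.), MeOH, 0 °C to rt
Reagents that add atoms: none
Why: Base-catalysed transesterification of the strained five-membered carbonate with methanol should free the cis-diol without touching a stereocentre, and the low temperature avoids cycloreversion.

Step 3
Reactants: 4 meso endo,endo-diol
Product: 5 (1R,2R,3R,4S)-3-hydroxy-7-oxabicyclo[2.2.1]hept-5-en-2-yl benzoate (both oxygens endo)
Conditions: BzCl (1.0 equiv), Cu(OTf)2 (5 mol %), 2,2′-isopropylidenebis[(4R)-4-phenyl-2-oxazoline] (5 mol %), iPr2NEt, CH2Cl2, −40 °C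
Reagents that add atoms: benzoyl chloride O=C(Cl)c1ccccc1
Why: In this catalytic enantioselective desymmetrisation by acylation, the diol chelates the chiral divalent copper bis(oxazoline) complex so that only one of the two enantiotopic hydroxyls is activated towards BzCl, which fixes the absolute configuration of the four existing stereocentres and installs the C1 benzoate of the target.

Step 4
Reactants: 5 endo hydroxy benzoate
Product: 6 (1R,2S,4S)-3-oxo-7-oxabicyclo[2.2.1]hept-5-en-2-yl benzoate (endo benzoate)
Conditions: Dess–Martin periodinane, CH2Cl2, 0 °C to rt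
Reagents that add atoms: none
Why: The Dess–Martin oxidation is neutral and non-basic, so it should convert the remaining endo carbinol (C6) into the ketone before 1,2-benzoyl migration can racemise 5, and without epimerising C1 or opening the bridge.

Step 5
Reactants: 7 4-methoxybenzyl alcohol; 8 tributyl(iodomethyl)stannane
Product: 10 tributyl{[(4-methoxybenzyl)oxy]methyl}stannane, via sodium 4-methoxybenzyl oxide 9 (not isolated)
Conditions: NaH, THF/DMF, 0 °C to rt
Reagents that add atoms: none
Why: This is a Williamson ether synthesis in which alkoxide 9 displaces iodide from the unhindered primary iodomethylstannane by SN2.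

Step 6
Reactants: 10 tributyl{[(4-methoxybenzyl)oxy]methyl}stannane; 6 endo benzoyloxy ketone
Product: 13 (1R,2S,3R,4S)-3-hydroxy-3-{[(4-methoxybenzyl)oxy]methyl}-7-oxabicyclo[2.2.1]hept-5-en-2-yl benzoate (OH and OBz endo; CH2OPMB exo), via alkoxymethyllithium 11 (not isolated), via alkoxymethylcerium dichloride 12 (not isolated)
Conditions: 10, n-BuLi, THF, −78 °C; anhydrous CeCl3, −78 °C; then 6, −78 °C; H2O quench
Reagents that add atoms: none
Why: Tin–lithium exchange and transmetalation give a weakly basic organocerium reagent whose 1,2-addition to the strained, very electrophilic ketone should outrun enolisation and ester attack, and approach from the open exo face of the 7-oxanorbornenone sets C6 with CH2O exo and OH endo (cis to O1, trans to O5).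

Step 7
Reactants: 13 tertiary carbinol
Product: 14 (1S,4R,5S,6R)-4-(benzoyloxy)-5,6-dihydroxy-6-{[(4-methoxybenzyl)oxy]methyl}cyclohex-2-en-1-yl benzoate
Conditions: [Rh(cod)Cl]2 (cat.), (R)-1-[(S)-2-(diphenylphosphino)ferrocenyl]ethyldi-tert-butylphosphine (cat.), AgOTf then Bu4NI (cat.), PhCO2H, Et3N, THF, 65 °C
Reagents that add atoms: benzoic acid O=C(O)c1ccccc1
Why: In this rhodium-catalysed ring opening of an oxabicyclic alkene with a carboxylate nucleophile, monovalent rhodium should insert from the exo face into the bridgehead C2–O bond remote from the exo CH2OPMB group, and benzoate should attack C4 from the endo face past the small endo hydroxyl (anti SN2′), which sets C4 trans to O5, moves the alkene to C2=C3 and frees O5–H.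

Step 8
Reactants: 14 PMB ether
Product: 15 (1S,4R,5S,6R)-4-(benzoyloxy)-5,6-dihydroxy-6-(hydroxymethyl)cyclohex-2-en-1-yl benzoate (CNP0212417.5)
Conditions: DDQ, CH2Cl2/pH 7 aqueous buffer, 0 °C to rt
Reagents that add atoms: none
Why: Oxidative cleavage of the electron-rich 4-methoxybenzyl ether by DDQ runs under neutral conditions, so the primary hydroxyl should be released without benzoyl migration and without touching a stereocentre.

Compound list
1 | furan | c1ccoc1 | starting material
2 | vinylene carbonate (1,3-dioxol-2-one) | O=C1OC=CO1 | starting material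
3 | endo-(3aR,4S,7R,7aS)-3a,4,7,7a-tetrahydro-4,7-epoxy-1,3-benzodioxol-2-one (meso) | O=C1O[C@H]2[C@H]3C=C[C@H](O3)[C@H]2O1 | intermediate
4 | (1R,2R,3S,4S)-7-oxabicyclo[2.2.1]hept-5-ene-2,3-diol (meso endo,endo-diol) | O[C@H]1[C@H]2C=C[C@H](O2)[C@H]1O | intermediate
5 | (1R,2R,3R,4S)-3-hydroxy-7-oxabicyclo[2.2.1]hept-5-en-2-yl benzoate | O=C(O[C@H]1[C@H]2C=C[C@H](O2)[C@H]1O)c1ccccc1 | intermediate
6 | (1R,2S,4S)-3-oxo-7-oxabicyclo[2.2.1]hept-5-en-2-yl benzoate | O=C(O[C@H]1[C@H]2C=C[C@H](O2)C1=O)c1ccccc1 | intermediate
7 | 4-methoxybenzyl alcohol | COc1ccc(CO)cc1 | starting material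
8 | tributyl(iodomethyl)stannane | CCCC[Sn](CCCC)(CCCC)CI | starting material
9 | sodium 4-methoxybenzyl oxide (not isolated) | [Na+].[O-]Cc1ccc(OC)cc1 | intermediate
10 | tributyl{[(4-methoxybenzyl)oxy]methyl}stannane | CCCC[Sn](CCCC)(CCCC)COCc1ccc(OC)cc1 | intermediate
11 | {[(4-methoxybenzyl)oxy]methyl}lithium (not isolated) | [Li]COCc1ccc(OC)cc1 | intermediate
12 | {[(4-methoxybenzyl)oxy]methyl}cerium dichloride (not isolated) | Cl[Ce](Cl)COCc1ccc(OC)cc1 | intermediate
13 | (1R,2S,3R,4S)-3-hydroxy-3-{[(4-methoxybenzyl)oxy]methyl}-7-oxabicyclo[2.2.1]hept-5-en-2-yl benzoate | O=C(O[C@H]1[C@H]2C=C[C@H](O2)[C@]1(O)COCc1ccc(OC)cc1)c1ccccc1 | intermediate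
14 | (1S,4R,5S,6R)-4-(benzoyloxy)-5,6-dihydroxy-6-{[(4-methoxybenzyl)oxy]methyl}cyclohex-2-en-1-yl benzoate | O=C(O[C@H]1C=C[C@@H](OC(=O)c2ccccc2)[C@H](O)[C@]1(O)COCc1ccc(OC)cc1)c1ccccc1 | intermediate
15 | (1S,4R,5S,6R)-4-(benzoyloxy)-5,6-dihydroxy-6-(hydroxymethyl)cyclohex-2-en-1-yl benzoate (CNP0212417.5) | O=C(O[C@H]1C=C[C@@H](OC(=O)c2ccccc2)[C@H](O)[C@]1(O)CO)c1ccccc1 | target

Total step count: 8. Longest linear sequence: 7 (steps 1, 2, 3, 4, 6, 7, 8).

Steps most likely to fail

Step 7.
- What may go wrong: the catalyst may cleave the other bridgehead C–O bond. Insertion may be slow because both endo substituents crowd the face from which benzoate must arrive. Benzoyl groups may migrate in the warm amine-buffered medium.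

Step 6.
- What may go wrong: the α-benzoyloxy ketone may enolise, followed by β-elimination of the oxygen bridge and aromatisation. The reagent may attack the ester. The benzoyl group may migrate within the alkoxide.
- Fallback: it sets out from 6 and comes back at 15, using a silicon-masked hydroxymethyl Grignard reagent and an endgame without a protecting group.
- (Isopropoxydimethylsilyl)methylmagnesium chloride (THF, −78 °C) adds from the exo face to give the β-hydroxysilane F1.
- Tamao–Fleming oxidation (H2O2, KF, KHCO3, THF/MeOH) gives the endo carbinol with a free exo hydroxymethyl group, F2.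
- The conditions of step 7 applied to F2 lead straight to 15.

Step 3.
- What may go wrong: discrimination between the enantiotopic hydroxyls may be insufficient. Double acylation may occur. Compound 5 may racemise through 1,2-benzoyl migration.
- Fallback: it sets out from 4 and comes back at 5, moving the symmetry-breaking event to an enzymatic ester hydrolysis.
- Ac2O/pyridine gives the meso diacetate F3.
- A lipase selected by screening (pH 7 buffer) hydrolyses the acetate on C1 to give the monoacetate F4.
- BzCl/pyridine gives the acetate benzoate F5.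
- The same class of enzyme, which accepts acetates but not benzoates, removes the remaining acetate to give 5.

Further compounds
F1 | step 6 | (1R,2S,3R,4S)-3-hydroxy-3-{[isopropoxy(dimethyl)silyl]methyl}-7-oxabicyclo[2.2.1]hept-5-en-2-yl benzoate | O=C(O[C@H]1[C@H]2C=C[C@H](O2)[C@]1(O)C[Si](C)(C)OC(C)C)c1ccccc1
F2 | step 6 | (1R,2S,3R,4S)-3-hydroxy-3-(hydroxymethyl)-7-oxabicyclo[2.2.1]hept-5-en-2-yl benzoate | O=C(O[C@H]1[C@H]2C=C[C@H](O2)[C@]1(O)CO)c1ccccc1
F3 | step 3 | (1R,2S,3R,4S)-7-oxabicyclo[2.2.1]hept-5-ene-2,3-diyl diacetate (meso, endo,endo) | CC(=O)O[C@H]1[C@H]2C=C[C@H](O2)[C@H]1OC(C)=O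
F4 | step 3 | (1S,2S,3S,4R)-3-hydroxy-7-oxabicyclo[2.2.1]hept-5-en-2-yl acetate | O[C@H]1[C@H]2C=C[C@H](O2)[C@H]1OC(C)=O
F5 | step 3 | (1R,2S,3R,4S)-3-acetoxy-7-oxabicyclo[2.2.1]hept-5-en-2-yl benzoate | O=C(O[C@H]1[C@H]2C=C[C@H](O2)[C@H]1OC(C)=O)c1ccccc1
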